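The nearest neighbour of the moment asked about is this flask at its own start, with 0.960 M of partner against 0.80 M of substrate.

    substrate + free catalyst ⇌ catalyst intermediate A (K1 = 1.1 L mol⁻¹, k1 = 10000 L mol⁻¹ min⁻¹)
    catalyst intermediate A → catalyst intermediate B (k2 = 280 min⁻¹)
    partner + catalyst intermediate B → catalyst intermediate C (k3 = 650 L mol⁻¹ min⁻¹)
    catalyst intermediate C → catalyst intermediate D (k4 = 34000 min⁻¹)
    catalyst intermediate D → free catalyst + target (k5 = 840 min⁻¹)
    partner → decomposed reagent (k6 = 0.10 min⁻¹)
    substrate ⇌ dormant form (K7 = 0.33, k7 = 0.059 min⁻¹)

substrate 0.80 M; partner 1.20 equiv; free catalyst 0.057 mol%

- apparent order in partner when 50% of the substrate are converted (percent change of the rate of making target for one percent more partner charged)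

- what has gone from substrate into another species counts as reacted, even if it can come back
- charge of substrate (flask): 0.80 M

1. Near steady turnover, each catalyst form's share of the catalyst equals its share of one turn. Partner order runs on a scale from zero, with no wait at catalyst intermediate B, to one, with a turn that is nothing but that wait; the local order is that wait's share. Intermediates A, C and D together take 0.00479 min. At 0.400 M of substrate, free catalyst waits 0.00837 min.

2. The catalyst charged is 4.56 × 10⁻⁴ M. With the dormant form at equilibrium with substrate, c(target) at the conversion asked about is 0.268 M. The dormant form relaxes with half-life 2.91 min, shorter than the estimated run, so that equilibrium is the assumption taken.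

3. Partner goes once per target and also decays. Against c(target) this balance is linear, so an extra portion of partner survives as exp(−decay constant × t), where t is the run time without the partner wait. With the substrate wait averaged straight between its ends, t is 6.50 min, survival 0.522, c(partner) 0.237 M, and the order 0.696.

4. The weak link is that average: the wait goes as one over c(substrate), so the straight mean runs higher than the true mean, ln(2) times the wait at half conversion. Now t is 6.22 min, survival 0.537, and c(partner) 0.248 M.

5. The turnover time, the sum of every stay in one turn, is 0.0194 min. The partner wait is 32.0% of it, about a third. One percent more charged leaves 2.07 percent more partner, so the order is 0.664.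

The forecast says 0.72, reasoning that “1% more charged means about 2% more remaining at that conversion”.

The flask gives 0.65, reached at 8.24 min with free catalyst at 43.1% of the catalyst. The turnover time carried over turns the catalyst charged into 0.0236 M min⁻¹ of target, and the flask makes target at 0.0235 M min⁻¹.

The constants belong to no real substance, and the outcome is calculated.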